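## Retrosynthetic overview

1. Target ⇒ (four O-benzyl ethers removed last) ⇒ cut both C3–CH2Ar bonds: a bis(α-hydroxy-β-benzyl lactone) on the biaryl core plus two equivalents of 4-(benzyloxy)-3-methoxybenzyl bromide (benzyl bromide fragment, from vanillin).
2. Bis(α-hydroxy lactone) ⇒ enolate hydroxylation and catalytic asymmetric hydrogenation (sets both C4) of a bis(butenolide).
3. Bis(butenolide) ⇒ cut both aryl–CH2 bonds (Suzuki): a biaryl bis(boronate) (biaryl fragment, from two molecules of vanillin via divanillin) plus two equivalents of 4-(bromomethyl)butenolide (butenolide fragment).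
4. Ring order: the lactone ring is the only ring built. It is closed first, in the butenolide fragment, by an intramolecular Knoevenagel–Doebner aldol condensation (C3–C4 bond) of a dihydroxyacetone malonic half-ester. All benzene rings come from vanillin.

## Assumptions

Assumption: the SMILES is taken as it stands, (3R,4R) in both lactones (benzyl groups trans, OH cis to the C4 benzyl); the biaryl axis has only two ortho substituents and is not a stereo-element.
Assumption: in step 11 the (R)-BINAP complex is written as the hand that gives the (S) lactone; a trial run decides, and the mirror-image ligand is used if it gives (R).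

## Route

Step 1
Reactants: 1 1,3-dihydroxyacetone (sold as its dimer)
Product: 2 1-[(tert-butyldimethylsilyl)oxy]-3-hydroxypropan-2-one
Conditions: TBSCl (1.0 equiv; 1 in twofold excess), imidazole, DMF, 0 °C to rt
Reagents that add atoms: tert-butyldimethylsilyl chloride, CC(C)(C)[Si](C)(C)Cl
Why: Statistical mono-silylation (silyl ether formation) of the symmetric ketodiol gives the mono-ether, separated from bis-ether by chromatography; no stereocentre.

Step 2
Reactants: 2 1-[(tert-butyldimethylsilyl)oxy]-3-hydroxypropan-2-one; 3 Meldrum's acid (2,2-dimethyl-1,3-dioxane-4,6-dione)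
Product: 4 3-{3-[(tert-butyldimethylsilyl)oxy]-2-oxopropoxy}-3-oxopropanoic acid
Conditions: toluene, 90 °C, 3 h
Reagents that add atoms: none
Why: Thermal acylation of an alcohol by Meldrum's acid (ring opening with loss of acetone) is the standard entry to malonic half-esters and leaves the silyl ether intact.

Step 3
Reactants: 4 3-{3-[(tert-butyldimethylsilyl)oxy]-2-oxopropoxy}-3-oxopropanoic acid
Product: 7 4-{[(tert-butyldimethylsilyl)oxy]methyl}furan-2(5H)-one, via aldol adduct 5 (not isolated), via butenolide acid 6 (not isolated)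
Conditions: pyridine, piperidine (0.2 equiv), rt then 95 °C
Reagents that add atoms: none
Why: Intramolecular Knoevenagel–Doebner aldol condensation: the malonate carbon adds 5-exo-trig to the activated α,α'-dioxygenated ketone, forming the C3–C4 bond and closing the lactone ring, then dehydration and amine-promoted decarboxylation give the conjugated butenolide; no stereocentre.

Step 4
Reactants: 7 4-{[(tert-butyldimethylsilyl)oxy]methyl}furan-2(5H)-one
Product: 8 4-(bromomethyl)furan-2(5H)-one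
Conditions: Ph3PBr2 (1.3 equiv), CH2Cl2, 0 °C to rt
Reagents that add atoms: dibromotriphenylphosphorane, BrP(Br)(c1ccccc1)(c1ccccc1)c1ccccc1
Why: Appel-type displacement: the phosphorane turns a primary silyl ether directly into the bromide under neutral conditions that the butenolide tolerates.

Step 5
Reactants: 9 vanillin (2 equiv)
Product: 10 divanillin (6,6'-dihydroxy-5,5'-dimethoxy[1,1'-biphenyl]-3,3'-dicarbaldehyde)
Conditions: FeSO4·7H2O (cat.), Na2S2O8 (0.55 equiv per vanillin), H2O, 80 °C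
Reagents that add atoms: vanillin (second molecule), COc1cc(C=O)ccc1O
Why: Oxidative phenol coupling (dehydrodimerisation): two molecules of 9 are oxidised to phenoxy radicals that join at the only free ortho position with loss of two hydrogens, giving the 5,5' biaryl bond of the target; the dimer precipitates from water.

Step 6
Reactants: 10 divanillin
Product: 11 6,6'-bis(benzyloxy)-5,5'-dimethoxy[1,1'-biphenyl]-3,3'-dicarbaldehyde
Conditions: BnBr, K2CO3, DMF, 70 °C
Reagents that add atoms: benzyl bromide, BrCc1ccccc1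
Why: Williamson etherification protects both phenols as benzyl ethers that survive every later step and fall off in the final hydrogenolysis.

Step 7
Reactants: 11 6,6'-bis(benzyloxy)-5,5'-dimethoxy[1,1'-biphenyl]-3,3'-dicarbaldehyde
Product: 13 6,6'-bis(benzyloxy)-5,5'-dimethoxy[1,1'-biphenyl]-3,3'-diol, via bis(formate) 12 (not isolated)
Conditions: mCPBA, CH2Cl2, rt; then K2CO3 (cat.), MeOH, rt
Reagents that add atoms: 3-chloroperoxybenzoic acid, OOC(=O)c1cccc(Cl)c1
Why: Dakin-type Baeyer–Villiger oxidation, in which the electron-rich para-alkoxyaryl group migrates to give the aryl formate, followed by methanolysis to the phenol.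

Step 8
Reactants: 13 6,6'-bis(benzyloxy)-5,5'-dimethoxy[1,1'-biphenyl]-3,3'-diol
Product: 14 6,6'-bis(benzyloxy)-5,5'-dimethoxy[1,1'-biphenyl]-3,3'-diyl bis(trifluoromethanesulfonate)
Conditions: Tf2O, pyridine, CH2Cl2, 0 °C
Reagents that add atoms: trifluoromethanesulfonic anhydride, O=S(=O)(OS(=O)(=O)C(F)(F)F)C(F)(F)F
Why: O-sulfonylation turns the phenols into aryl triflates ready for palladium chemistry.

Step 9
Reactants: 14 6,6'-bis(benzyloxy)-5,5'-dimethoxy[1,1'-biphenyl]-3,3'-diyl bis(trifluoromethanesulfonate)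
Product: 15 2,2'-[6,6'-bis(benzyloxy)-5,5'-dimethoxy[1,1'-biphenyl]-3,3'-diyl]bis(4,4,5,5-tetramethyl-1,3,2-dioxaborolane)
Conditions: B2pin2, PdCl2(dppf) (5 mol%), KOAc, 1,4-dioxane, 90 °C
Reagents that add atoms: bis(pinacolato)diboron, CC1(C)OB(OC1(C)C)B1OC(C)(C)C(C)(C)O1
Why: Miyaura borylation of the unhindered aryl triflates puts boron para to each benzyloxy group, where the benzylic carbon must go.

Step 10
Reactants: 15 2,2'-[6,6'-bis(benzyloxy)-5,5'-dimethoxy[1,1'-biphenyl]-3,3'-diyl]bis(4,4,5,5-tetramethyl-1,3,2-dioxaborolane); 8 4-(bromomethyl)furan-2(5H)-one (2.6 equiv)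
Product: 16 4,4'-{[6,6'-bis(benzyloxy)-5,5'-dimethoxy[1,1'-biphenyl]-3,3'-diyl]bis(methylene)}bis[furan-2(5H)-one]
Conditions: Pd(PPh3)4 (5 mol%), CsF, THF, 60 °C
Reagents that add atoms: none
Why: Twofold Suzuki–Miyaura sp2–sp3 coupling: the allylic bromide adds oxidatively to zerovalent palladium, fluoride-assisted transmetalation follows, and reductive elimination at the unhindered CH2 terminus keeps the C=C conjugated with the lactone.

Step 11
Reactants: 16 4,4'-{[6,6'-bis(benzyloxy)-5,5'-dimethoxy[1,1'-biphenyl]-3,3'-diyl]bis(methylene)}bis[furan-2(5H)-one]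
Product: 17 (4S,4'S)-4,4'-{[6,6'-bis(benzyloxy)-5,5'-dimethoxy[1,1'-biphenyl]-3,3'-diyl]bis(methylene)}bis(oxolan-2-one)
Conditions: H2 (100 atm), Ru(OAc)2[(R)-BINAP] (2 mol%), CH2Cl2–MeOH, 50 °C
Reagents that add atoms: none
Why: Noyori-type asymmetric hydrogenation of a β-substituted butenolide: the chiral Ru–BINAP catalyst adds H2 to one face of each C=C and sets both C4 centres as S by catalyst control, the minor meso-type diastereomer from the two independent reductions being removed by chromatography or crystallisation, while benzyl ethers are untouched by this homogeneous catalyst.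

Step 12
Reactants: 17 (4S,4'S)-4,4'-{[6,6'-bis(benzyloxy)-5,5'-dimethoxy[1,1'-biphenyl]-3,3'-diyl]bis(methylene)}bis(oxolan-2-one)
Product: 19 (3S,3'S,4R,4'R)-4,4'-{[6,6'-bis(benzyloxy)-5,5'-dimethoxy[1,1'-biphenyl]-3,3'-diyl]bis(methylene)}bis(3-hydroxyoxolan-2-one), via dipotassium bis(enolate) 18 (not isolated)
Conditions: KN(SiMe3)2 (2.3 equiv), THF, −78 °C; 2-(phenylsulfonyl)-3-phenyloxaziridine, −78 °C; AcOH
Reagents that add atoms: 2-(phenylsulfonyl)-3-phenyloxaziridine, O=S(=O)(c1ccccc1)N1OC1c1ccccc1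
Why: Davis enolate hydroxylation brings oxygen in anti to the C4 substituent (trans product shown); this C3 centre is erased again in step 16, so its purity is immaterial and C4 (now labelled R only through the priority change) is untouched.

Step 13
Reactants: 9 vanillin
Product: 20 4-(benzyloxy)-3-methoxybenzaldehyde
Conditions: BnBr, K2CO3, DMF, rt
Reagents that add atoms: benzyl bromide, BrCc1ccccc1
Why: Williamson etherification of the phenol.

Step 14
Reactants: 20 4-(benzyloxy)-3-methoxybenzaldehyde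
Product: 21 [4-(benzyloxy)-3-methoxyphenyl]methanol
Conditions: NaBH4, MeOH, 0 °C
Reagents that add atoms: none
Why: Borohydride reduction of the aldehyde to the benzylic alcohol.

Step 15
Reactants: 21 [4-(benzyloxy)-3-methoxyphenyl]methanol
Product: 22 1-(benzyloxy)-4-(bromomethyl)-2-methoxybenzene
Conditions: PBr3, Et2O, 0 °C (used fresh)
Reagents that add atoms: phosphorus tribromide, BrP(Br)Br
Why: Bromination of the electron-rich benzylic alcohol by SN2 displacement of the phosphite ester.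

Step 16
Reactants: 19 (3S,3'S,4R,4'R)-4,4'-{[6,6'-bis(benzyloxy)-5,5'-dimethoxy[1,1'-biphenyl]-3,3'-diyl]bis(methylene)}bis(3-hydroxyoxolan-2-one); 22 1-(benzyloxy)-4-(bromomethyl)-2-methoxybenzene (2.6 equiv)
Product: 24 (3R,3'R,4R,4'R)-4,4'-{[6,6'-bis(benzyloxy)-5,5'-dimethoxy[1,1'-biphenyl]-3,3'-diyl]bis(methylene)}bis{3-[4-(benzyloxy)-3-methoxybenzyl]-3-hydroxyoxolan-2-one}, via tetralithium bis(enediolate) 23 (not isolated)
Conditions: LiN(iPr)2 (4.6 equiv), THF–DMPU, −78 to −40 °C; 22, −78 to −20 °C; AcOH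
Reagents that add atoms: none
Why: Frater–Seebach-type C-alkylation of the α-alkoxide enolate dianion: the benzyl bromide approaches planar C3 anti to the C4 benzyl group, so the new benzyl ends trans and the hydroxyl cis to it, which is the (3R,4R) arrangement of the target.

Step 17
Reactants: 24 (3R,3'R,4R,4'R)-4,4'-{[6,6'-bis(benzyloxy)-5,5'-dimethoxy[1,1'-biphenyl]-3,3'-diyl]bis(methylene)}bis{3-[4-(benzyloxy)-3-methoxybenzyl]-3-hydroxyoxolan-2-one}
Product: 25 bis-5,5-nortrachelogenin [(3R,3'R,4R,4'R)-4,4'-[(6,6'-dihydroxy-5,5'-dimethoxy[1,1'-biphenyl]-3,3'-diyl)bis(methylene)]bis[3-hydroxy-3-(4-hydroxy-3-methoxybenzyl)oxolan-2-one]]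
Conditions: H2 (1 atm), Pd/C (10 wt% Pd), EtOAc–MeOH, rt
Reagents that add atoms: none
Why: Hydrogenolysis cleaves the four aryl benzyl ethers and leaves the lactones, the tertiary alcohols and all four stereocentres untouched.

## Compound list

1 | 1,3-dihydroxyacetone | OCC(=O)CO | starting material
2 | 1-[(tert-butyldimethylsilyl)oxy]-3-hydroxypropan-2-one | CC(C)(C)[Si](C)(C)OCC(=O)CO | intermediate
3 | Meldrum's acid (2,2-dimethyl-1,3-dioxane-4,6-dione) | CC1(C)OC(=O)CC(=O)O1 | starting material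
4 | 3-{3-[(tert-butyldimethylsilyl)oxy]-2-oxopropoxy}-3-oxopropanoic acid | CC(C)(C)[Si](C)(C)OCC(=O)COC(=O)CC(=O)O | intermediate
5 | 4-{[(tert-butyldimethylsilyl)oxy]methyl}-4-hydroxy-2-oxooxolane-3-carboxylic acid (aldol adduct, not isolated) | CC(C)(C)[Si](C)(C)OCC1(O)COC(=O)C1C(=O)O | intermediate
6 | 4-{[(tert-butyldimethylsilyl)oxy]methyl}-2-oxo-2,5-dihydrofuran-3-carboxylic acid (not isolated) | CC(C)(C)[Si](C)(C)OCC1=C(C(=O)O)C(=O)OC1 | intermediate
7 | 4-{[(tert-butyldimethylsilyl)oxy]methyl}furan-2(5H)-one | CC(C)(C)[Si](C)(C)OCC1=CC(=O)OC1 | intermediate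
8 | 4-(bromomethyl)furan-2(5H)-one | BrCC1=CC(=O)OC1 | intermediate
9 | vanillin | COc1cc(C=O)ccc1O | starting material
10 | divanillin | COc1cc(C=O)cc(c1O)-c1cc(C=O)cc(OC)c1O | intermediate
11 | 6,6'-bis(benzyloxy)-5,5'-dimethoxy[1,1'-biphenyl]-3,3'-dicarbaldehyde | O=Cc1cc(OC)c(OCc2ccccc2)c(c1)-c1cc(C=O)cc(OC)c1OCc1ccccc1 | intermediate
12 | 6,6'-bis(benzyloxy)-5,5'-dimethoxy[1,1'-biphenyl]-3,3'-diyl diformate (not isolated) | O=COc1cc(OC)c(OCc2ccccc2)c(c1)-c1cc(OC=O)cc(OC)c1OCc1ccccc1 | intermediate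
13 | 6,6'-bis(benzyloxy)-5,5'-dimethoxy[1,1'-biphenyl]-3,3'-diol | Oc1cc(OC)c(OCc2ccccc2)c(c1)-c1cc(O)cc(OC)c1OCc1ccccc1 | intermediate
14 | 6,6'-bis(benzyloxy)-5,5'-dimethoxy[1,1'-biphenyl]-3,3'-diyl bis(trifluoromethanesulfonate) | O=S(=O)(Oc1cc(OC)c(OCc2ccccc2)c(c1)-c1cc(OS(=O)(=O)C(F)(F)F)cc(OC)c1OCc1ccccc1)C(F)(F)F | intermediate
15 | 2,2'-[6,6'-bis(benzyloxy)-5,5'-dimethoxy[1,1'-biphenyl]-3,3'-diyl]bis(4,4,5,5-tetramethyl-1,3,2-dioxaborolane) | CC1(C)OB(OC1(C)C)c1cc(OC)c(OCc2ccccc2)c(c1)-c1cc(cc(OC)c1OCc1ccccc1)B1OC(C)(C)C(C)(C)O1 | intermediate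
16 | 4,4'-{[6,6'-bis(benzyloxy)-5,5'-dimethoxy[1,1'-biphenyl]-3,3'-diyl]bis(methylene)}bis[furan-2(5H)-one] | O=C1OCC(Cc2cc(OC)c(OCc3ccccc3)c(c2)-c2cc(CC3=CC(=O)OC3)cc(OC)c2OCc2ccccc2)=C1 | intermediate
17 | (4S,4'S)-4,4'-{[6,6'-bis(benzyloxy)-5,5'-dimethoxy[1,1'-biphenyl]-3,3'-diyl]bis(methylene)}bis(oxolan-2-one) | COc1cc(C[C@@H]2COC(=O)C2)cc(c1OCc1ccccc1)-c1cc(C[C@@H]2COC(=O)C2)cc(OC)c1OCc1ccccc1 | intermediate
18 | dipotassium bis(enolate) of 17 (not isolated) | [K+].[K+].COc1cc(C[C@@H]2COC([O-])=C2)cc(c1OCc1ccccc1)-c1cc(C[C@@H]2COC([O-])=C2)cc(OC)c1OCc1ccccc1 | intermediate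
19 | (3S,3'S,4R,4'R)-4,4'-{[6,6'-bis(benzyloxy)-5,5'-dimethoxy[1,1'-biphenyl]-3,3'-diyl]bis(methylene)}bis(3-hydroxyoxolan-2-one) (OH trans to the C4 benzyl) | COc1cc(C[C@@H]2COC(=O)[C@H]2O)cc(c1OCc1ccccc1)-c1cc(C[C@@H]2COC(=O)[C@H]2O)cc(OC)c1OCc1ccccc1 | intermediate
20 | 4-(benzyloxy)-3-methoxybenzaldehyde | COc1cc(C=O)ccc1OCc1ccccc1 | intermediate
21 | [4-(benzyloxy)-3-methoxyphenyl]methanol | COc1cc(CO)ccc1OCc1ccccc1 | intermediate
22 | 1-(benzyloxy)-4-(bromomethyl)-2-methoxybenzene | COc1cc(CBr)ccc1OCc1ccccc1 | intermediate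
23 | tetralithium bis(enediolate) of 19 (not isolated) | [Li+].[Li+].[Li+].[Li+].COc1cc(C[C@@H]2COC([O-])=C2[O-])cc(c1OCc1ccccc1)-c1cc(C[C@@H]2COC([O-])=C2[O-])cc(OC)c1OCc1ccccc1 | intermediate
24 | tetra-O-benzyl bis-5,5-nortrachelogenin, (3R,3'R,4R,4'R) | COc1cc(C[C@]2(O)C(=O)OC[C@H]2Cc2cc(OC)c(OCc3ccccc3)c(-c3cc(C[C@@H]4COC(=O)[C@@]4(O)Cc4ccc(OCc5ccccc5)c(OC)c4)cc(OC)c3OCc3ccccc3)c2)ccc1OCc1ccccc1 | intermediate
25 | bis-5,5-nortrachelogenin, (3R,3'R,4R,4'R) | COc1cc(C[C@]2(O)C(=O)OC[C@H]2Cc2cc(OC)c(O)c(-c3cc(C[C@@H]4COC(=O)[C@@]4(O)Cc4ccc(O)c(OC)c4)cc(OC)c3O)c2)ccc1O | target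

## Step count and risks

Total step count: 17.

Longest linear sequence: 10 steps (vanillin 9 → 10 → 11 → 13 → 14 → 15 → 16 → 17 → 19 → 24 → 25; steps 5–12, 16, 17). The butenolide branch (steps 1–4) and the benzyl bromide branch (steps 13–15) run in parallel. 10 of 17 is below two thirds.

Three steps most likely to fail:

Step 3 (one-pot Knoevenagel–Doebner ring closure). The ketone may condense sluggishly or the butenolide acid 6 may resist decarboxylation. Fallback: close the ring by a zinc-enolate (Reformatsky-type) intramolecular aldol addition instead. Setting out from ketol 2, acylation with bromoacetyl bromide (pyridine, CH2Cl2, 0 °C) gives 3-[(tert-butyldimethylsilyl)oxy]-2-oxopropyl bromoacetate F1. Activated Zn dust in THF at 50 °C then closes the ring to 4-{[(tert-butyldimethylsilyl)oxy]methyl}-4-hydroxyoxolan-2-one F2. Dehydration with SOCl2/pyridine at 0 °C comes back to the route at butenolide 7.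

Step 10 (twofold Suzuki coupling). The allylic bromide 8 and the product butenolide are base-sensitive (γ-deprotonation, double-bond migration). Fallback: a base-free π-allyl coupling through a carbonate. Setting out from silyl ether 7, HF·pyridine (THF, 0 °C) gives 4-(hydroxymethyl)furan-2(5H)-one F3. Methyl chloroformate/pyridine converts it into methyl (5-oxo-2,5-dihydrofuran-3-yl)methyl carbonate F4. Pd(PPh3)4 in THF at 60 °C without added base couples F4 with bis(boronate) 15, the methoxide released on ionisation activating boron, and the route is rejoined at bis(butenolide) 16.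

Step 16 (twofold dianion benzylation). The tetra-anion may be poorly soluble, or O-alkylation and incomplete second alkylation may compete. Fallback: bring the benzylic carbon in as the more reactive aldehyde. Setting out from diol 19 (deprotonated as before to 23), aldol addition to 4-(benzyloxy)-3-methoxybenzaldehyde 20, again anti to the C4 benzyl group, gives the bis(β-hydroxy) adduct, tetra-O-benzyl 7,7'-dihydroxy-bis-5,5-nortrachelogenin F5 (carbinol epimers irrelevant). Hydrogenolysis (H2, Pd(OH)2/C, EtOH–AcOH) removes both benzylic hydroxyls together with the four benzyl ethers and comes back to the route directly at target 25.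

Further compounds

F1 | step 3 | 3-[(tert-butyldimethylsilyl)oxy]-2-oxopropyl bromoacetate | CC(C)(C)[Si](C)(C)OCC(=O)COC(=O)CBr
F2 | step 3 | 4-{[(tert-butyldimethylsilyl)oxy]methyl}-4-hydroxyoxolan-2-one | CC(C)(C)[Si](C)(C)OCC1(O)CC(=O)OC1
F3 | step 10 | 4-(hydroxymethyl)furan-2(5H)-one | OCC1=CC(=O)OC1
F4 | step 10 | methyl (5-oxo-2,5-dihydrofuran-3-yl)methyl carbonate | COC(=O)OCC1=CC(=O)OC1
F5 | step 16 | tetra-O-benzyl 7,7'-dihydroxy-bis-5,5-nortrachelogenin (extra OH on each new benzylic carbon) | COc1cc(C(O)[C@]2(O)C(=O)OC[C@H]2Cc2cc(OC)c(OCc3ccccc3)c(-c3cc(C[C@@H]4COC(=O)[C@@]4(O)C(O)c4ccc(OCc5ccccc5)c(OC)c4)cc(OC)c3OCc3ccccc3)c2)ccc1OCc1ccccc1
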